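The constants used here were drawn at random within sensible limits, and the outcome is calculated.

I begin from the late end of these runs and ask how much target stands after 5.0 h.

    substrate + free enzyme → target + free enzyme, rate k1*[substrate]*[free enzyme]/(1 + ([substrate]/Km1) + ([target]/Kp1)) (Km1 = 20 mM, Kp1 = 0.29 mM, k1 = 2900 L mol⁻¹ s⁻¹, Ea1 = 38.0 kJ mol⁻¹)
    free enzyme → unfolded enzyme (k2 = 5.5 × 10⁻⁷ s⁻¹, Ea2 = 202 kJ mol⁻¹)
    free enzyme + added ligand ⇌ idle complex (K3 = 8.3 × 10⁶ L mol⁻¹, k3 = 25 L mol⁻¹ s⁻¹, Ea3 = 50.0 kJ mol⁻¹, ΔH3 = −43.0 kJ mol⁻¹)
    target → over-reaction product (k4 = 1.9 × 10⁻⁵ s⁻¹, Ea4 = 108 kJ mol⁻¹)
    (constants at 30 °C)

common to all: substrate 17 mM; free enzyme 3.4 µM; added ligand 9.7 µM; time 5.0 h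
- gamma: temperature 50 °C
- theta: temperature 30 °C
- beta: temperature 10 °C

- which flask leads in amount of target, in percent of the substrate charged ("all alike" within 1.5 percentage points) (gamma / theta / beta / all alike)
- how much target is there at the end, in percent of the substrate charged: gamma
- how much target is there at the end, in percent of the substrate charged: theta
- how much target is there at the end, in percent of the substrate charged: beta

- the constants hold at 30 °C; other temperatures follow from the activation energies and enthalpies

I reckon the rate, not the contents, and I start with beta, the cold flask. In beta free enzyme gives the substrate a pace of 12.2 h⁻¹, and the line below the rate law starts at 1.85, so the starting pace is 6.62 h⁻¹.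

The concentration that sets the order of this rate is Kp, 0.29 mM, which lies far below the substrate charged. Soon the target term outweighs the rest of that line, and the rate runs as substrate over target: this is product inhibition. With half the substrate turned, target has raised the line by a factor 16.6, and the lower substrate costs a further factor 2.

Added ligand slows the rate as well, capturing free enzyme in beta at a starting pace of 0.215 h⁻¹. Release from the idle complex, 8.00 × 10⁻⁴ h⁻¹, and unfolding, 6.89 × 10⁻⁶ h⁻¹, are both far slower than capture, so I drop them. As ligand falls along with the enzyme it takes, the mean free share of the enzyme in beta over the run comes to 63.7%.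

Now I add up the slowing. The pace times the time times the mean free share times Kp over the substrate charged is 0.665, and this stall number gives my estimate of the end: minus the logarithm of the share of substrate left, less the share used, equals it. For beta that leaves 24.1% of the substrate, so I expect about 75.9% as target, less a little over-reaction.

The rule assumes that target stays in the flask. Target lasts 302 h in beta, 14.6 h in theta and 1.03 h in gamma, so it lasts longer in beta than in the warmer flasks. Of the target made at the very start, 98.4% remains at the end in beta, 71.0% in theta and 0.779% in gamma, more in beta than in either of the others, so I name beta the leader and carry the stall number no further up in temperature.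

The forecast says beta, with 5.5% for gamma, 61% for theta and 74% for beta, and gives as its ground “the steep temperature dependence of over-reaction”. The simulation gives 4.88% in gamma, 60.3% in theta and 74.0% in beta, so beta leads, and beta holds 25.1% of its substrate at the end against my 24.1%.

The neighbour of beta is charged with 4.2 mM of substrate, with everything else held. The pace stays as it was, and free enzyme ends at 39.2% of the enzyme charged, as in beta, so the stall number grows by the factor 4.05 to 2.69. The same rule then leaves 2.56% of the substrate. The simulated neighbour holds 3.3% of its substrate at the end, with 95.4% as target and 1.38% as over-reaction product.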